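**Retrosynthetic overview**
- The target is an isovanillin core with a (2R)-2-acetoxytridecyl chain at C2 and a second phenol at C6. No ring is formed in the route: the benzene ring is bought as 2-bromoisovanillin.
- Last disconnection: the aryl C6–O bond, made by oxidising the C3 phenol to the para-quinone and reducing it to the hydroquinone.
- Key disconnection: the secondary C–O bond of the acetate, made enantioselectively by aldehyde-directed anti-Markovnikov addition of acetic acid to an (E)-aryl alkene. This sets the only stereocenter and installs the acetate directly, so no free alcohol can close onto the aldehyde as a lactol.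
- The alkene comes from 2-bromoisovanillin and 1-tridecyne by hydroboration and Suzuki coupling, with the phenol capped as its acetate in the same pot.

Assumption: the tert-leucine enantiomer in the new step is the one that gives the configuration drawn; the first run shows the sense of induction.

**Route**

Step 1
Reactants: 1 2-bromo-3-hydroxy-4-methoxybenzaldehyde (2-bromoisovanillin); 2 1-tridecyne; 3 pinacolborane
Product: 6 3-acetoxy-4-methoxy-2-[(E)-tridec-1-en-1-yl]benzaldehyde, via alkenyl pinacolboronate 4 (not isolated), via phenol styrene 5 (not isolated)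
Conditions: 2, 3 (1.05 equiv), Cy2BH (5 mol %), neat, rt; then 1, Pd(OAc)2 (3 mol %), SPhos (6 mol %), K3PO4 (3 equiv), THF/H2O 10:1, 65 °C; then Ac2O (4 equiv), 0 °C → rt
Reagents that add atoms: acetic anhydride, CC(=O)OC(C)=O
Why: Syn hydroboration of the terminal alkyne gives the (E)-alkenylboronate, Suzuki–Miyaura coupling joins it with retention of geometry to the hindered ortho-formyl bromide, and the phenoxide is acetylated in the same pot so that no free ortho-hydroxystyrene enters step 2; no stereocenter is formed.

Step 2
Reactants: 6 3-acetoxy-4-methoxy-2-[(E)-tridec-1-en-1-yl]benzaldehyde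
Product: 7 3-acetoxy-2-[(2R)-2-acetoxytridecyl]-4-methoxybenzaldehyde
Conditions: Pd(OAc)2 (10 mol %), tert-leucine (25 mol %; enantiomer chosen for (R)-7), AcOH/HFIP 1:3, 50 °C, N2
Reagents that add atoms: acetic acid, CC(=O)O
Why: Proposed new method: the aldehyde condenses reversibly with tert-leucine to an imino-carboxylate that binds divalent palladium as an N,O-chelate and holds it on the neighbouring alkene; outer-sphere anti attack of acetate must then occur at the distal carbon (C2 of the chain), because only palladium on the benzylic carbon closes a six-membered palladacycle fused to the five-membered amino-acid chelate, which overrides the usual benzylic (Markovnikov) preference of a styrene; the tert-butyl group of the chosen enantiomer blocks one alkene face so acetate adds to the Re face of C2 and gives R; protonolysis of the benzylic C–Pd bond by AcOH returns divalent palladium without any redox change and imine hydrolysis releases 7 and the amino acid; the aryl acetate cap and the twisted, formyl-deactivated styrene suppress acid-catalysed Markovnikov addition and phenol cyclisation; closest known reaction types are auxiliary-directed anti-nucleopalladation/protodepalladation hydrofunctionalisation of alkenyl amides and transient-imine-directed enantioselective reductive Heck hydroarylation of alkenyl benzaldehydes, neither of which has been shown for enantioselective hydroacyloxylation of an aryl alkene.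

Step 3
Reactants: 7 3-acetoxy-2-[(2R)-2-acetoxytridecyl]-4-methoxybenzaldehyde
Product: 8 2-[(2R)-2-acetoxytridecyl]-3-hydroxy-4-methoxybenzaldehyde
Conditions: K2CO3 (0.2 equiv), MeOH, 0 °C, 20 min; AcOH quench
Reagents that add atoms: none
Why: Base-catalysed transesterification cleaves the aryl acetate (phenoxide leaving group) far faster than the secondary alkyl acetate at 0 °C, and the stereocenter is untouched because its C–O bond is not broken.

Step 4
Reactants: 8 2-[(2R)-2-acetoxytridecyl]-3-hydroxy-4-methoxybenzaldehyde
Product: 10 2-[(2R)-2-acetoxytridecyl]-3,6-dihydroxy-4-methoxybenzaldehyde, via formylquinone 9 (not isolated)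
Conditions: (KSO3)2NO (2.5 equiv), KH2PO4, acetone/H2O, 0 °C → rt; then aq Na2S2O4, EtOAc, rt
Reagents that add atoms: potassium nitrosodisulfonate (Fremy's salt), [K+].[K+].[O]N(S(=O)(=O)[O-])S(=O)(=O)[O-]
Why: Teuber oxidation: one nitroxide abstracts the phenolic hydrogen and a second delivers oxygen to the free para carbon (C6) to give the para-quinone, which dithionite reduces at once to the hydroquinone; the near-neutral medium leaves the alkyl acetate, the aldehyde and the stereocenter alone.

**Compound list**

1 | 2-bromo-3-hydroxy-4-methoxybenzaldehyde | O=Cc1ccc(OC)c(O)c1Br | starting material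
2 | 1-tridecyne | CCCCCCCCCCCC#C | starting material
3 | pinacolborane (4,4,5,5-tetramethyl-1,3,2-dioxaborolane) | CC1(C)OBOC1(C)C | starting material
4 | 4,4,5,5-tetramethyl-2-[(E)-tridec-1-en-1-yl]-1,3,2-dioxaborolane | CCCCCCCCCCC/C=C/B1OC(C)(C)C(C)(C)O1 | intermediate
5 | 3-hydroxy-4-methoxy-2-[(E)-tridec-1-en-1-yl]benzaldehyde | CCCCCCCCCCC/C=C/c1c(O)c(OC)ccc1C=O | intermediate
6 | 3-acetoxy-4-methoxy-2-[(E)-tridec-1-en-1-yl]benzaldehyde | CCCCCCCCCCC/C=C/c1c(OC(C)=O)c(OC)ccc1C=O | intermediate
7 | 3-acetoxy-2-[(2R)-2-acetoxytridecyl]-4-methoxybenzaldehyde | CCCCCCCCCCC[C@H](Cc1c(OC(C)=O)c(OC)ccc1C=O)OC(C)=O | intermediate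
8 | 2-[(2R)-2-acetoxytridecyl]-3-hydroxy-4-methoxybenzaldehyde | CCCCCCCCCCC[C@H](Cc1c(O)c(OC)ccc1C=O)OC(C)=O | intermediate
9 | (2R)-1-(2-formyl-5-methoxy-3,6-dioxocyclohexa-1,4-dien-1-yl)tridecan-2-yl acetate | CCCCCCCCCCC[C@H](CC1=C(C=O)C(=O)C=C(OC)C1=O)OC(C)=O | intermediate
10 | 2-[(2R)-2-acetoxytridecyl]-3,6-dihydroxy-4-methoxybenzaldehyde | CCCCCCCCCCC[C@H](Cc1c(O)c(OC)cc(O)c1C=O)OC(C)=O | target

**Totals**

Total step count: 4. Longest linear sequence: 4.

**Steps most likely to fail**

Step 2 (the new hydroacetoxylation). The risks are Wacker-type β-hydride elimination to an enol acetate, slow protonolysis of the benzylic C–Pd bond, and insufficient enantioselectivity. The fallback uses known chemistry, sets out from 1 and comes back to the route at 8.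
- Acetalisation of 1 with ethylene glycol (p-TsOH cat., toluene, Dean–Stark) gives 2-bromo-3-(1,3-dioxolan-2-yl)-6-methoxyphenol F1.
- MOMCl/i-Pr2NEt converts it into 2-[2-bromo-4-methoxy-3-(methoxymethoxy)phenyl]-1,3-dioxolane F2.
- Separately, decylmagnesium bromide opens (R)-epichlorohydrin (CuI cat., THF, −40 °C) to (R)-1-chlorotridecan-2-ol F3, which NaOH closes to (R)-2-undecyloxirane F4.
- Bromine–lithium exchange on F2 (n-BuLi, THF, −78 °C), transmetalation (MgBr2·OEt2, CuI 10 mol %), opening of F4 at its CH2 terminus and Ac2O quench of the alkoxide give (R)-1-[6-(1,3-dioxolan-2-yl)-3-methoxy-2-(methoxymethoxy)phenyl]tridecan-2-yl acetate F5.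
- 2 M HCl/THF at 40 °C removes the dioxolane and the MOM ether and delivers 8.
- The stereocenter comes from the chiral pool and is never broken.

Step 4 (Teuber oxidation and reduction). The risks are sluggish oxidation of a phenol that carries a formyl group and the high electrophilicity of formylquinone 9. The fallback sets out from 7 and comes back at 10.
- The known palladium-catalysed, transient-imine-directed ortho C–H hydroxylation of benzaldehydes (Pd(OAc)2, 4-chloroanthranilic acid, 1-fluoro-2,4,6-trimethylpyridinium triflate, p-TsOH, AcOH, 90 °C) places oxygen on C6, the only free ortho position. It gives 3-acetoxy-2-[(2R)-2-acetoxytridecyl]-6-hydroxy-4-methoxybenzaldehyde F6.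
- The K2CO3/MeOH methanolysis of step 3 then removes the aryl acetate and gives 10 with no quinone on the way.

Step 1 (one-pot hydroboration, Suzuki coupling and acetylation). The risks are slow coupling of the doubly ortho-substituted bromide with a long-chain alkenylboronate and protodeboronation. The fallback sets out from 1 and comes back at 6.
- Suzuki–Miyaura vinylation of 1 with potassium vinyltrifluoroborate (PdCl2(dppf), K2CO3, THF/H2O, 70 °C) gives 3-hydroxy-4-methoxy-2-vinylbenzaldehyde F7.
- Ac2O/pyridine gives 3-acetoxy-4-methoxy-2-vinylbenzaldehyde F8.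
- Cross-metathesis of F8 with 1-tridecene (second-generation Hoveyda–Grubbs catalyst, CH2Cl2, 40 °C) gives the (E)-alkene 6.

**Further compounds**

F1 | step 2 | 2-bromo-3-(1,3-dioxolan-2-yl)-6-methoxyphenol | COc1ccc(C2OCCO2)c(Br)c1O
F2 | step 2 | 2-[2-bromo-4-methoxy-3-(methoxymethoxy)phenyl]-1,3-dioxolane | COCOc1c(OC)ccc(C2OCCO2)c1Br
F3 | step 2 | (R)-1-chlorotridecan-2-ol | CCCCCCCCCCC[C@H](CCl)O
F4 | step 2 | (R)-2-undecyloxirane | CCCCCCCCCCC[C@@H]1CO1
F5 | step 2 | (R)-1-[6-(1,3-dioxolan-2-yl)-3-methoxy-2-(methoxymethoxy)phenyl]tridecan-2-yl acetate | CCCCCCCCCCC[C@H](Cc1c(OCOC)c(OC)ccc1C1OCCO1)OC(C)=O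
F6 | step 4 | 3-acetoxy-2-[(2R)-2-acetoxytridecyl]-6-hydroxy-4-methoxybenzaldehyde | CCCCCCCCCCC[C@H](Cc1c(OC(C)=O)c(OC)cc(O)c1C=O)OC(C)=O
F7 | step 1 | 3-hydroxy-4-methoxy-2-vinylbenzaldehyde | C=Cc1c(O)c(OC)ccc1C=O
F8 | step 1 | 3-acetoxy-4-methoxy-2-vinylbenzaldehyde | C=Cc1c(OC(C)=O)c(OC)ccc1C=O
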